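In a one-step world D passes straight into L, and the climb bends over exponentially to a plateau.

all flasks: E 0.55 mM

| flask | D | remark | time |
|---|---|---|---|
| teal | 0.050 M | the very flask that is asked about, followed so far |  |
| green | 0.034 M | run made earlier |  |
| flask | 0.050 M |  | 10 h |

| teal: time / h | teal: L / % | green: time / min | green: L / % |
|---|---|---|---|
| 0.833 | 8 | 6.00 | 2 |
| 2.00 | 12 | 15.0 | 4 |
| 4.00 | 14 | 30.0 | 6 |
| 6.00 | 16 | 50.0 | 8 |

(scatter of a reading: 1.5 percentage points)

- amounts and yields of L count X too
- given per volume of solution although it is solid: X
- what is added takes up no volume worth counting
- steps under discussion: X <-> L; D -> J; E + J -> E + L; 2 E -> Q; D -> Z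

- elm: at 10 h add D, 50.0% of the amount charged, then wait 10 h
- oak: change nothing and wait 10 h more
- alder: at 10 h add E, 100% of the amount charged, then wait 10 h

* L, in percent of the D first charged, at 10 h
* the remedy with the largest gain of L, or "none" below 2 percentage points (elm / oak / alder / none)
* L present, in percent of the D first charged, after elm
* L present, in percent of the D first charged, after oak

The teal flask did not look like that: it was still climbing at 6.00 h, and the green run matched it at equal times, 8% at 50.0 min, so I read percentages as independent of the charge. I integrated one rate. Two E going to Q make E fall as one over time, once past its first half-life (second-order deactivation). L forms at a rate of E times J, so with J roughly steady the integral is a logarithm.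

The teal readings at 0.833 h and 6.00 h gave 4.1 percentage points, the log gain: the points of L won per factor e of elapsed time.

From below, the teal flask had 16% at 6.00 h, and L goes nowhere but into X, which is counted. From above, the climb was slowing, so its last pace carried straight on to 10 h gave 20.0%. The log gain tightened this to 18.1%, give or take 1.5 points, and put oak at 20.9%. Elm, if the gain follows the material, gave 22.3%. Oak's gain was 2.8 points and elm's 4.2 points. Alder puts E back but no new material, and the readings did not tell me how much material stood behind L, so I put no figure on its gain. It had to earn a quarter of the 18.1% reckoned for the first 10 h to pass elm, so I chose alder.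

The forecast said 18.5%, inside my bracket, with oak 21%, elm 23% and alder best: “This curve rises with log time, not towards an exponential plateau”.

    X ⇌ L, rate k1*(cs1 - [L]) while solid is left; crystals form when [L] > cs1 (solubility = 13.0 mM, k = 4.00 min⁻¹)
    D → J (k = 0.0360 min⁻¹)
    E + J → E + L (k = 27.0 L mol⁻¹ min⁻¹)
    2 E → Q (k = 60.0 L mol⁻¹ min⁻¹)
    D → Z (k = 0.0680 min⁻¹)

The flask gave 18.0%, with oak 20.4% against my 20.9% and elm 22.8%. Alder gained the most, 9.4 points, against 4.8 points for elm and 2.4 points for oak. The same log gain, run backwards from the 6.00 h reading to a neighbouring flask read at 2.5 h with its amounts held, gave 12.4%, and that neighbouring flask held 12.3% of L.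

The runs are simulated with constants of no real substance, noise included.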